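**Retrosynthetic overview**

1. Numbering and enabling feature: ring A = C10–C1–C2–C3(=O)–C4(Me2)–C5; ring B = C5=C6(OH)–C7(=O)–C8(Me)=C9(side chain)–C10(Me). Ring B is a cyclohexa-2,5-dienone whose C7 carbonyl is para to the quaternary C10, i.e. the C10-alkylated keto form of a catechol, and C1 is β to the ring A ketone C3. The C10–C1 bond is therefore a Michael bond, and cutting it leaves an aromatic catechol with a vinyl ketone on C5.
2. Key disconnection C10–C1: a catalyst-controlled dearomative 6-endo Michael cyclisation of that catechol closes ring A last, sets C10, and gives the dienone, the diosphenol and the C3 ketone at their final oxidation level in the last step.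
3. The catechol: aryl–C13 bond by B-alkyl Suzuki coupling; the hexasubstituted arene from 4-bromo-3,5-dimethylphenol (ortho-formylation, O-prenylation and aromatic Claisen rearrangement for the C5–C4 bond, Dakin oxidation).
4. The oxepane–cyclohexane half: both rings and three of its four stereocenters from one Lewis-acid cascade of a bis-epoxide (Shi epoxidation) terminated by an allylsilane; the fourth stereocenter by hydrogenation.
5. Ring order: oxepane and cyclohexane together (step 7), aromatic ring B bought, ring A last (step 22).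

Key step: step 22

Remark (numbering): primed locants C1'–C11' follow 2-oxabicyclo[5.4.0]undecane (C1' = O-bearing ring-fusion CH, O2', C3' = CMe2, C4' = C=O or carbinol, C7' = methyl-bearing ring fusion, C8' = carbon carrying the side chain, C9' = CH–CH3). Acyclic precursors carry dodecane locants.

Assumption: the D-fructose-derived Shi ketone gives its usual (R,R) sense with E-trisubstituted alkenes. The sense of induction of the squaramide in step 22 cannot be taken from a precedent: the route is written for the catalyst pseudoenantiomer that gives 10S. The carbinol carbon made in step 18 is carried as both epimers because step 20 removes it.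

**Route**

Step 1
Reactants: 1 geranyl bromide; 2 ethyl acetoacetate
Product: 4 ethyl (6E)-7,11-dimethyl-3-oxododeca-6,10-dienoate, via ethyl acetoacetate dianion 3 (not isolated)
Conditions: 2, NaH, THF, 0 °C; n-BuLi, 0 °C; then 1, 0 °C to rt; aq. NH4Cl
Reagents that add atoms: none
Why: γ-alkylation of the acetoacetate dianion by an allylic bromide takes place at the more basic terminal carbon and leaves the E-alkene untouched, and no stereocenter is formed.

Step 2
Reactants: 4 ethyl (6E)-7,11-dimethyl-3-oxododeca-6,10-dienoate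
Product: 6 ethyl (2Z,6E)-3-(diethoxyphosphoryloxy)-7,11-dimethyldodeca-2,6,10-trienoate, via sodium Z-enolate 5 (not isolated)
Conditions: NaH, Et2O, 0 °C; then (EtO)2P(O)Cl, 0 °C to rt
Reagents that add atoms: diethyl chlorophosphate, CCOP(=O)(Cl)OCC
Why: O-phosphorylation of the chelated sodium enolate of a β-keto ester keeps the Z geometry (phosphate cis to the ester), which fixes the alkene geometry that later places the side chain equatorially.

Step 3
Reactants: 6 ethyl (2Z,6E)-3-(diethoxyphosphoryloxy)-7,11-dimethyldodeca-2,6,10-trienoate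
Product: 7 ethyl (2Z,6E)-7,11-dimethyl-3-[(trimethylsilyl)methyl]dodeca-2,6,10-trienoate
Conditions: Me3SiCH2MgCl, Ni(acac)2 (5 mol%), THF, 0 °C to rt; aq. NH4Cl
Reagents that add atoms: (trimethylsilyl)methylmagnesium chloride, C[Si](C)(C)C[Mg]Cl
Why: nickel-catalysed Kumada-type coupling of β-keto ester enol phosphates with Me3SiCH2MgCl proceeds with retention of alkene geometry and tolerates the ester, giving the 2-substituted allylsilane with the silylmethyl group cis to the ester.

Step 4
Reactants: 7 ethyl (2Z,6E)-7,11-dimethyl-3-[(trimethylsilyl)methyl]dodeca-2,6,10-trienoate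
Product: 8 ethyl (2Z,6R,7R,10R)-6,7:10,11-diepoxy-7,11-dimethyl-3-[(trimethylsilyl)methyl]dodec-2-enoate
Conditions: D-fructose-derived Shi ketone (30 mol% per alkene), KHSO5 (Oxone), K2CO3, Bu4NHSO4, MeCN/CH2(OMe)2, aq. Na2B4O7 buffer (pH 10.5), 0 °C
Reagents that add atoms: potassium peroxymonosulfate (Oxone), [K+].[O-]S(=O)(=O)OO
Why: Shi asymmetric epoxidation oxidises the two electron-rich trisubstituted alkenes and spares the electron-poor enoate; the chiral dioxirane delivers oxygen through a spiro transition state to give the 6R,7R and 10R epoxides, of which C6 becomes the O-bearing ring-fusion carbon C1'.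

Step 5
Reactants: 8 ethyl (2Z,6R,7R,10R)-6,7:10,11-diepoxy-7,11-dimethyl-3-[(trimethylsilyl)methyl]dodec-2-enoate
Product: 9 (2Z,6R,7R,10R)-6,7:10,11-diepoxy-7,11-dimethyl-3-[(trimethylsilyl)methyl]dodec-2-en-1-ol
Conditions: i-Bu2AlH (2.2 equiv), CH2Cl2, −78 °C; aq. potassium sodium tartrate
Reagents that add atoms: none
Why: 1,2-reduction of the enoate by i-Bu2AlH at low temperature gives the allylic alcohol without opening the trisubstituted epoxides, and no stereocenter is touched.

Step 6
Reactants: 9 (2Z,6R,7R,10R)-6,7:10,11-diepoxy-7,11-dimethyl-3-[(trimethylsilyl)methyl]dodec-2-en-1-ol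
Product: 10 tert-butyldimethylsilyl ether of 9
Conditions: t-BuMe2SiCl, imidazole, CH2Cl2, 0 °C to rt
Reagents that add atoms: tert-butyldimethylsilyl chloride, CC(C)(C)[Si](C)(C)Cl
Why: standard silylation of the primary allylic alcohol removes the only free nucleophile that could intercept the epoxonium ions of the next step.

Step 7
Reactants: 10 tert-butyldimethylsilyl ether of 9
Product: 11 (1R,4R,7R,8S)-8-[(tert-butyldimethylsilyloxy)methyl]-3,3,7-trimethyl-9-methylidene-4-(trimethylsilyloxy)-2-oxabicyclo[5.4.0]undecane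
Conditions: Me3SiOTf (1.1 equiv), 2,6-di-tert-butyl-4-methylpyridine, CH2Cl2, −78 °C
Reagents that add atoms: trimethylsilyl trifluoromethanesulfonate, C[Si](C)(C)OS(=O)(=O)C(F)(F)F
Why: Lewis-acid-triggered epoxide-opening cascade with cation–olefin termination (tandem oxa-/carbacyclisation of a 1,5-bis-epoxide onto an allylsilane): the silylated 10,11-epoxide is opened at tertiary C11 by the oxygen of the 6,7-epoxide to give the oxepane, the bicyclic epoxonium ion is opened at tertiary C7 with inversion by C2 of the allylsilane through a chair transition state, so that C1' keeps the configuration of C6, C7' is inverted (trans ring fusion), CH2OTBS on C8' becomes equatorial because C1 is cis to the silylmethyl group, and loss of silicon leaves the exocyclic methylene at C9'.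

Step 8
Reactants: 11 (1R,4R,7R,8S)-8-[(tert-butyldimethylsilyloxy)methyl]-3,3,7-trimethyl-9-methylidene-4-(trimethylsilyloxy)-2-oxabicyclo[5.4.0]undecane
Product: 12 (1R,4R,7R,8S,9S)-8-[(tert-butyldimethylsilyloxy)methyl]-3,3,7,9-tetramethyl-4-(trimethylsilyloxy)-2-oxabicyclo[5.4.0]undecane
Conditions: H2 (1 atm), PtO2, EtOAc, rt
Reagents that add atoms: none
Why: in this heterogeneous hydrogenation the axial C7' methyl blocks one face of the exocyclic alkene, so hydrogen should be delivered to C9' from the opposite face and the new methyl should end axial and cis to the angular methyl (9'S).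

Step 9
Reactants: 12 (1R,4R,7R,8S,9S)-8-[(tert-butyldimethylsilyloxy)methyl]-3,3,7,9-tetramethyl-4-(trimethylsilyloxy)-2-oxabicyclo[5.4.0]undecane
Product: 13 (1R,4R,7R,8S,9S)-8-(hydroxymethyl)-3,3,7,9-tetramethyl-2-oxabicyclo[5.4.0]undecan-4-ol
Conditions: Bu4NF, THF, rt
Reagents that add atoms: none
Why: fluoride cleaves both silyl ethers under conditions that leave the ether ring and all stereocenters untouched.

Step 10
Reactants: 13 (1R,4R,7R,8S,9S)-8-(hydroxymethyl)-3,3,7,9-tetramethyl-2-oxabicyclo[5.4.0]undecan-4-ol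
Product: 14 (1R,7R,8S,9S)-3,3,7,9-tetramethyl-4-oxo-2-oxabicyclo[5.4.0]undecane-8-carbaldehyde
Conditions: Dess–Martin periodinane (2.5 equiv), CH2Cl2, 0 °C to rt
Reagents that add atoms: none
Why: Dess–Martin oxidation converts the primary and the secondary alcohol in one operation, and the α-stereocenter C8' already holds the formyl group in the more stable equatorial position, so epimerisation is not a threat.

Step 11
Reactants: 14 (1R,7R,8S,9S)-3,3,7,9-tetramethyl-4-oxo-2-oxabicyclo[5.4.0]undecane-8-carbaldehyde
Product: 15 (1R,7R,8S,9S)-8-ethenyl-3,3,7,9-tetramethyl-2-oxabicyclo[5.4.0]undecan-4-one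
Conditions: Ph3PCH3Br, KN(SiMe3)2, THF, 0 °C; then 14 (1.05 equiv ylide), −78 to 0 °C
Reagents that add atoms: methyltriphenylphosphonium bromide, C[P+](c1ccccc1)(c1ccccc1)c1ccccc1.[Br-]
Why: Wittig methylenation is chemoselective for the aldehyde over the hindered ketone flanked by the CMe2–O carbon and creates no stereocenter.

Step 12
Reactants: 16 4-bromo-3,5-dimethylphenol
Product: 17 3-bromo-6-hydroxy-2,4-dimethylbenzaldehyde
Conditions: MgCl2, Et3N, paraformaldehyde, MeCN, reflux; 1 M HCl
Reagents that add atoms: paraformaldehyde (as formaldehyde), C=O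
Why: magnesium-phenoxide-mediated ortho-formylation is ortho-specific, the two ortho positions of the symmetric phenol are equivalent, and the formyl carbon marks the site of the future C7 oxygen.

Step 13
Reactants: 17 3-bromo-6-hydroxy-2,4-dimethylbenzaldehyde
Product: 18 3-bromo-2,4-dimethyl-6-[(3-methylbut-2-en-1-yl)oxy]benzaldehyde
Conditions: prenyl bromide, K2CO3, DMF, rt
Reagents that add atoms: prenyl bromide (1-bromo-3-methylbut-2-ene), CC(C)=CCBr
Why: Williamson etherification of the acidic salicylaldehyde hydroxyl with a primary allylic bromide gives the aryl prenyl ether by SN2 attack at the unsubstituted terminus.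

Step 14
Reactants: 18 3-bromo-2,4-dimethyl-6-[(3-methylbut-2-en-1-yl)oxy]benzaldehyde
Product: 19 3-bromo-6-hydroxy-2,4-dimethyl-5-(2-methylbut-3-en-2-yl)benzaldehyde
Conditions: N,N-diethylaniline, 190 °C (sealed tube, Ar)
Reagents that add atoms: none
Why: aromatic Claisen rearrangement ([3,3]) can end only at the single free ortho carbon (C5), the para position being blocked by bromine, and transfers the prenyl group with allylic inversion, so the quaternary C4 with its two methyls is attached to C5 and the phenol is regenerated by tautomerisation.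

Step 15
Reactants: 19 3-bromo-6-hydroxy-2,4-dimethyl-5-(2-methylbut-3-en-2-yl)benzaldehyde
Product: 20 4-bromo-3,5-dimethyl-6-(2-methylbut-3-en-2-yl)benzene-1,2-diol
Conditions: H2O2 (30%), NaOH, THF/H2O, 0 °C to rt; 1 M HCl
Reagents that add atoms: hydrogen peroxide, OO
Why: Dakin oxidation of an ortho-hydroxybenzaldehyde (aryl migration in the hydroperoxide adduct, then hydrolysis of the formate) installs the C7 oxygen and does not touch the unactivated terminal alkene.

Step 16
Reactants: 20 4-bromo-3,5-dimethyl-6-(2-methylbut-3-en-2-yl)benzene-1,2-diol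
Product: 21 5-bromo-2,2-di-tert-butyl-4,6-dimethyl-7-(2-methylbut-3-en-2-yl)-1,3,2-benzodioxasilole
Conditions: t-Bu2Si(OTf)2, 2,6-lutidine, CH2Cl2, 0 °C
Reagents that add atoms: di-tert-butylsilyl bis(trifluoromethanesulfonate), CC(C)(C)[Si](OS(=O)(=O)C(F)(F)F)(OS(=O)(=O)C(F)(F)F)C(C)(C)C
Why: the cyclic silylene ties both catechol oxygens back in a five-membered ring, which suits the hindered C6 oxygen, withstands oxidants and organometallics, and is later removed by fluoride without base.

Step 17
Reactants: 21 5-bromo-2,2-di-tert-butyl-4,6-dimethyl-7-(2-methylbut-3-en-2-yl)-1,3,2-benzodioxasilole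
Product: 23 2-(5-bromo-2,2-di-tert-butyl-4,6-dimethyl-1,3,2-benzodioxasilol-7-yl)-2-methylpropanal, via vicinal diol 22 (not isolated)
Conditions: OsO4 (2 mol%), NaIO4, 2,6-lutidine, dioxane/H2O 3:1, rt
Reagents that add atoms: osmium tetroxide, O=[Os](=O)(=O)=O (carrier of the new oxygen); sodium periodate, [Na+].[O-]I(=O)(=O)=O (terminal oxidant)
Why: Lemieux–Johnson cleavage (dihydroxylation, then periodate scission) turns the terminal alkene into the non-enolisable aldehyde and avoids ozone on the electron-rich arene.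

Step 18
Reactants: 23 2-(5-bromo-2,2-di-tert-butyl-4,6-dimethyl-1,3,2-benzodioxasilol-7-yl)-2-methylpropanal
Product: 24 4-(5-bromo-2,2-di-tert-butyl-4,6-dimethyl-1,3,2-benzodioxasilol-7-yl)-4-methylpent-1-en-3-ol (both enantiomers)
Conditions: CH2=CHMgBr, THF, −78 °C; aq. NH4Cl
Reagents that add atoms: vinylmagnesium bromide, C=C[Mg]Br
Why: Grignard addition to the non-enolisable neopentyl aldehyde brings in C2 and C1, the aryl bromide does not exchange at −78 °C, and the new carbinol center is formed without control because step 20 removes it.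

Step 19
Reactants: 15 (1R,7R,8S,9S)-8-ethenyl-3,3,7,9-tetramethyl-2-oxabicyclo[5.4.0]undecan-4-one; 24 4-(5-bromo-2,2-di-tert-butyl-4,6-dimethyl-1,3,2-benzodioxasilol-7-yl)-4-methylpent-1-en-3-ol
Product: 26 4-{2,2-di-tert-butyl-4,6-dimethyl-5-[2-((1R,7R,8S,9S)-3,3,7,9-tetramethyl-4-oxo-2-oxabicyclo[5.4.0]undecan-8-yl)ethyl]-1,3,2-benzodioxasilol-7-yl}-4-methylpent-1-en-3-ol (both carbinol epimers), via B-alkyl-9-BBN borane 25 (not isolated)
Conditions: 15, 9-BBN (1.05 equiv), THF, rt; then 24 (1.2 equiv), Pd(OAc)2 (5 mol%), SPhos (10 mol%), K3PO4·H2O, THF, 60 °C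
Reagents that add atoms: none
Why: anti-Markovnikov hydroboration of the monosubstituted alkene is faster than reduction of the hindered ketone, and the B-alkyl Suzuki–Miyaura coupling with a bulky biarylphosphine joins the primary alkylborane to the di-ortho-substituted aryl bromide; the cheaper bromide is used in excess so that any residual borane cannot consume the valuable partner.

Step 20
Reactants: 26 coupled allylic alcohol
Product: 27 4-{2,2-di-tert-butyl-4,6-dimethyl-5-[2-((1R,7R,8S,9S)-3,3,7,9-tetramethyl-4-oxo-2-oxabicyclo[5.4.0]undecan-8-yl)ethyl]-1,3,2-benzodioxasilol-7-yl}-4-methylpent-1-en-3-one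
Conditions: Dess–Martin periodinane, CH2Cl2, 0 °C
Reagents that add atoms: none
Why: Dess–Martin oxidation of the allylic alcohol gives the vinyl ketone under neutral conditions with the catechol still masked, merges the two carbinol epimers, and would also re-oxidise any C4' alcohol formed in step 19.

Step 21
Reactants: 27 silylene-protected vinyl ketone
Product: 28 4-{2,3-dihydroxy-4,6-dimethyl-5-[2-((1R,7R,8S,9S)-3,3,7,9-tetramethyl-4-oxo-2-oxabicyclo[5.4.0]undecan-8-yl)ethyl]phenyl}-4-methylpent-1-en-3-one
Conditions: HF·pyridine, pyridine, THF, 0 °C; pH 7 buffer; used at once under Ar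
Reagents that add atoms: none
Why: fluoride cleaves the strained aryl silylene in a weakly acidic medium in which no phenoxide is present, so the free catechol should be released without an uncatalysed ring closure.

Step 22
Reactants: 28 catechol vinyl ketone
Product: 29 CNP0302807.1, (4aS)-8-hydroxy-1,1,4a,6-tetramethyl-5-{2-[(1R,7R,8S,9S)-3,3,7,9-tetramethyl-4-oxo-2-oxabicyclo[5.4.0]undecan-8-yl]ethyl}-3,4-dihydronaphthalene-2,7(1H,4aH)-dione
Conditions: quinidine- or quinine-derived 3,5-bis(trifluoromethyl)phenyl squaramide (10 mol%, whichever of the two gives the 10S product), degassed toluene, 4 Å molecular sieves, Ar, −20 °C to rt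
Reagents that add atoms: none
Why: Proposed new method: the quinuclidine nitrogen of the bifunctional catalyst deprotonates (hydrogen-bonds) the C7 hydroxyl while the squaramide N–H pair binds the C3 carbonyl of the s-trans vinyl ketone, so the catecholate attacks with C10, the carbon para to O7, on C1 and the resulting C3 enolate is protonated at C2; this is an intramolecular dearomative Michael addition, and the closest known reaction types are the thiourea- or squaramide-catalysed enantioselective dearomative Michael additions of naphthols and the base- or fluoride-induced intramolecular para-C-alkylations of phenoxides to 4,4-disubstituted cyclohexadienones. Ring A closes by one bond (C10–C1) in a 6-endo-trig mode with the ketone carbon C3 inside the ring, the geometry of a chalcone-to-flavanone closure, while the ipso alternative at C5 would be 5-endo-trig. The only new stereocenter, quaternary C10 (S), is set by the catalyst, which holds the tether over one face of the flat catechol; the four stereocenters of the oxepane–cyclohexane unit lie at least five bonds from C10 and should not bias the faces, so the step is run as catalyst-controlled. The step needs C-attack at C10 in place of O-attack by O6 (seven-membered aryl ether) or C-attack at C6: oxa-Michael and hemiketal formation are reversible, C6 carries oxygen and would give a less stable linearly conjugated α-ketol, and only C10 attack ends in the hydrogen-bonded cross-conjugated diosphenol that is the target itself. The new C–C σ bond and the release of the strain between the tert-alkyl group and its two ortho neighbours are estimated to outweigh the loss of aromaticity, and a low temperature keeps the closure under kinetic control.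

**Compound list**

1 | geranyl bromide, (2E)-1-bromo-3,7-dimethylocta-2,6-diene | CC(C)=CCC/C(C)=C/CBr | starting material
2 | ethyl acetoacetate | CCOC(=O)CC(C)=O | starting material
3 | ethyl acetoacetate dianion (sodium lithium salt) | [Na+].[Li+].CCOC(=O)[CH-]C(=O)[CH2-] | intermediate
4 | ethyl (6E)-7,11-dimethyl-3-oxododeca-6,10-dienoate | CCOC(=O)CC(=O)CC/C=C(C)/CCC=C(C)C | intermediate
5 | sodium Z-enolate of 4 | [Na+].CCOC(=O)/C=C(\[O-])CC/C=C(C)/CCC=C(C)C | intermediate
6 | ethyl (2Z,6E)-3-(diethoxyphosphoryloxy)-7,11-dimethyldodeca-2,6,10-trienoate | CCOC(=O)/C=C(\OP(=O)(OCC)OCC)CC/C=C(C)/CCC=C(C)C | intermediate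
7 | ethyl (2Z,6E)-7,11-dimethyl-3-[(trimethylsilyl)methyl]dodeca-2,6,10-trienoate | CCOC(=O)/C=C(\C[Si](C)(C)C)CC/C=C(C)/CCC=C(C)C | intermediate
8 | ethyl (2Z,6R,7R,10R)-6,7:10,11-diepoxy-7,11-dimethyl-3-[(trimethylsilyl)methyl]dodec-2-enoate | CCOC(=O)/C=C(\C[Si](C)(C)C)CC[C@H]1O[C@]1(C)CC[C@H]1OC1(C)C | intermediate
9 | (2Z,6R,7R,10R)-6,7:10,11-diepoxy-7,11-dimethyl-3-[(trimethylsilyl)methyl]dodec-2-en-1-ol | OC/C=C(\C[Si](C)(C)C)CC[C@H]1O[C@]1(C)CC[C@H]1OC1(C)C | intermediate
10 | tert-butyldimethylsilyl ether of 9 | CC(C)(C)[Si](C)(C)OC/C=C(\C[Si](C)(C)C)CC[C@H]1O[C@]1(C)CC[C@H]1OC1(C)C | intermediate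
11 | (1R,4R,7R,8S)-8-[(tert-butyldimethylsilyloxy)methyl]-3,3,7-trimethyl-9-methylidene-4-(trimethylsilyloxy)-2-oxabicyclo[5.4.0]undecane (trans-fused; CH2OTBS equatorial, cis to the angular methyl) | CC(C)(C)[Si](C)(C)OC[C@H]1C(=C)CC[C@H]2OC(C)(C)[C@H](O[Si](C)(C)C)CC[C@@]21C | intermediate
12 | (1R,4R,7R,8S,9S)-8-[(tert-butyldimethylsilyloxy)methyl]-3,3,7,9-tetramethyl-4-(trimethylsilyloxy)-2-oxabicyclo[5.4.0]undecane (C9' methyl axial, cis to the angular methyl) | CC(C)(C)[Si](C)(C)OC[C@H]1[C@@H](C)CC[C@H]2OC(C)(C)[C@H](O[Si](C)(C)C)CC[C@@]21C | intermediate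
13 | (1R,4R,7R,8S,9S)-8-(hydroxymethyl)-3,3,7,9-tetramethyl-2-oxabicyclo[5.4.0]undecan-4-ol | OC[C@H]1[C@@H](C)CC[C@H]2OC(C)(C)[C@H](O)CC[C@@]21C | intermediate
14 | (1R,7R,8S,9S)-3,3,7,9-tetramethyl-4-oxo-2-oxabicyclo[5.4.0]undecane-8-carbaldehyde | O=C[C@H]1[C@@H](C)CC[C@H]2OC(C)(C)C(=O)CC[C@@]21C | intermediate
15 | (1R,7R,8S,9S)-8-ethenyl-3,3,7,9-tetramethyl-2-oxabicyclo[5.4.0]undecan-4-one | C=C[C@H]1[C@@H](C)CC[C@H]2OC(C)(C)C(=O)CC[C@@]21C | intermediate
16 | 4-bromo-3,5-dimethylphenol | Cc1cc(O)cc(C)c1Br | starting material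
17 | 3-bromo-6-hydroxy-2,4-dimethylbenzaldehyde | O=Cc1c(O)cc(C)c(Br)c1C | intermediate
18 | 3-bromo-2,4-dimethyl-6-[(3-methylbut-2-en-1-yl)oxy]benzaldehyde | O=Cc1c(OCC=C(C)C)cc(C)c(Br)c1C | intermediate
19 | 3-bromo-6-hydroxy-2,4-dimethyl-5-(2-methylbut-3-en-2-yl)benzaldehyde | O=Cc1c(O)c(C(C)(C)C=C)c(C)c(Br)c1C | intermediate
20 | 4-bromo-3,5-dimethyl-6-(2-methylbut-3-en-2-yl)benzene-1,2-diol | Oc1c(O)c(C(C)(C)C=C)c(C)c(Br)c1C | intermediate
21 | 5-bromo-2,2-di-tert-butyl-4,6-dimethyl-7-(2-methylbut-3-en-2-yl)-1,3,2-benzodioxasilole | CC(C)(C)[Si]1(C(C)(C)C)Oc2c(O1)c(C(C)(C)C=C)c(C)c(Br)c2C | intermediate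
22 | 3-(5-bromo-2,2-di-tert-butyl-4,6-dimethyl-1,3,2-benzodioxasilol-7-yl)-3-methylbutane-1,2-diol | CC(C)(C)[Si]1(C(C)(C)C)Oc2c(O1)c(C(C)(C)C(O)CO)c(C)c(Br)c2C | intermediate
23 | 2-(5-bromo-2,2-di-tert-butyl-4,6-dimethyl-1,3,2-benzodioxasilol-7-yl)-2-methylpropanal | CC(C)(C)[Si]1(C(C)(C)C)Oc2c(O1)c(C(C)(C)C=O)c(C)c(Br)c2C | intermediate
24 | 4-(5-bromo-2,2-di-tert-butyl-4,6-dimethyl-1,3,2-benzodioxasilol-7-yl)-4-methylpent-1-en-3-ol (both enantiomers) | CC(C)(C)[Si]1(C(C)(C)C)Oc2c(O1)c(C(C)(C)C(O)C=C)c(C)c(Br)c2C | intermediate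
25 | B-alkyl-9-BBN borane from 15 (boron on the terminal carbon of the former vinyl group) | C1CC2CCCC(C1)B2CC[C@H]3[C@@H](C)CC[C@H]4OC(C)(C)C(=O)CC[C@@]43C | intermediate
26 | 4-{2,2-di-tert-butyl-4,6-dimethyl-5-[2-((1R,7R,8S,9S)-3,3,7,9-tetramethyl-4-oxo-2-oxabicyclo[5.4.0]undecan-8-yl)ethyl]-1,3,2-benzodioxasilol-7-yl}-4-methylpent-1-en-3-ol (both carbinol epimers) | CC(C)(C)[Si]1(C(C)(C)C)Oc2c(O1)c(C(C)(C)C(O)C=C)c(C)c(CC[C@H]3[C@@H](C)CC[C@H]4OC(C)(C)C(=O)CC[C@@]43C)c2C | intermediate
27 | 4-{2,2-di-tert-butyl-4,6-dimethyl-5-[2-((1R,7R,8S,9S)-3,3,7,9-tetramethyl-4-oxo-2-oxabicyclo[5.4.0]undecan-8-yl)ethyl]-1,3,2-benzodioxasilol-7-yl}-4-methylpent-1-en-3-one | CC(C)(C)[Si]1(C(C)(C)C)Oc2c(O1)c(C(C)(C)C(=O)C=C)c(C)c(CC[C@H]3[C@@H](C)CC[C@H]4OC(C)(C)C(=O)CC[C@@]43C)c2C | intermediate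
28 | 4-{2,3-dihydroxy-4,6-dimethyl-5-[2-((1R,7R,8S,9S)-3,3,7,9-tetramethyl-4-oxo-2-oxabicyclo[5.4.0]undecan-8-yl)ethyl]phenyl}-4-methylpent-1-en-3-one | Oc1c(O)c(C(C)(C)C(=O)C=C)c(C)c(CC[C@H]2[C@@H](C)CC[C@H]3OC(C)(C)C(=O)CC[C@@]32C)c1C | intermediate
29 | CNP0302807.1, (4aS)-8-hydroxy-1,1,4a,6-tetramethyl-5-{2-[(1R,7R,8S,9S)-3,3,7,9-tetramethyl-4-oxo-2-oxabicyclo[5.4.0]undecan-8-yl]ethyl}-3,4-dihydronaphthalene-2,7(1H,4aH)-dione | CC1=C(CC[C@H]2[C@@H](C)CC[C@H]3OC(C)(C)C(=O)CC[C@@]32C)[C@]2(C)CCC(=O)C(C)(C)C2=C(O)C1=O | target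

**Step count and risks**

Total steps: 22. Longest linear sequence: 15 steps (steps 1–11, then 19–22).

Steps most likely to fail:

Step 22 (key step). The ring closure may be thermodynamically too weakly driven or may equilibrate, which would erode the C10 ratio, or the catalyst may control the face poorly. The fallback closes the same C10–C1 bond by an irreversible intramolecular para-C-alkylation of the phenoxide, a known dearomatisation, at the alcohol oxidation level of C3. It sets out from 26: hydroboration of the vinyl group (9-BBN, then NaBO3) should give the 1,3-diol F1, and selective sulfonylation of its primary hydroxyl (TsCl, pyridine) the tosylate F2. Bu4NF in THF/t-BuOH should then remove the silylene and let the catecholate alkylate at C10 with closure of the six-membered ring, giving the ring A alcohol F3 as a mixture of C10 epimers; these are diastereomers and would be separated by chromatography. Oxidation of the ring A alcohol with Pr4NRuO4 and N-methylmorpholine N-oxide returns to 29.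

Step 14. The Claisen rearrangement must end at an ortho carbon flanked by a methyl group; it may be slow and compete with loss of the prenyl group or with cyclisation of the product phenol onto its new alkene. The fallback builds the quaternary benzylic carbon by 1,4-addition to an ortho-quinone methide instead. It sets out from 16: acetylation (Ac2O, pyridine) gives the aryl acetate F4, Fries rearrangement (AlCl3, 130 °C) the ortho-hydroxyacetophenone F5, and Boc2O with 4-(dimethylamino)pyridine the aryl carbonate F6. MeMgBr followed by CH2=CHMgBr (THF, −78 to 0 °C) should add to the ketone, trigger Boc transfer and elimination to the dimethyl ortho-quinone methide, and add the vinyl group to it, giving the reverse-prenyl phenol F7. Its magnesium-mediated ortho-formylation (MgCl2, Et3N, paraformaldehyde) returns to 19.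

Step 8. Facial selectivity may be poor, or the exocyclic alkene may migrate into the ring before it is reduced. The fallback replaces hydrogenation by hydroboration with a bulky borane, which puts hydrogen on C9' from the same open face with higher selectivity, and then removes the oxygen. It sets out from 11: 9-BBN followed by H2O2 in pH 7 buffer should give the axial hydroxymethyl compound F8, I2/PPh3/imidazole the iodide F9, and reduction with Bu3SnH and azobisisobutyronitrile returns to 12.

**Further compounds**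

F1 | step 22 | 1,3-diol from hydroboration–oxidation of 26 (4-aryl-4-methylpentane-1,3-diol, aryl as in 26) | CC(C)(C)[Si]1(C(C)(C)C)Oc2c(O1)c(C(C)(C)C(O)CCO)c(C)c(CC[C@H]3[C@@H](C)CC[C@H]4OC(C)(C)C(=O)CC[C@@]43C)c2C
F2 | step 22 | primary p-toluenesulfonate of F1 | CC(C)(C)[Si]1(C(C)(C)C)Oc2c(O1)c(C(C)(C)C(O)CCOS(=O)(=O)c5ccc(C)cc5)c(C)c(CC[C@H]3[C@@H](C)CC[C@H]4OC(C)(C)C(=O)CC[C@@]43C)c2C
F3 | step 22 | ring A alcohol corresponding to 29 (C3 carbinol in place of the C3 ketone; 10S epimer shown) | CC1=C(CC[C@H]2[C@@H](C)CC[C@H]3OC(C)(C)C(=O)CC[C@@]32C)[C@]2(C)CCC(O)C(C)(C)C2=C(O)C1=O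
F4 | step 14 | 4-bromo-3,5-dimethylphenyl acetate | CC(=O)Oc1cc(C)c(Br)c(C)c1
F5 | step 14 | 1-(3-bromo-6-hydroxy-2,4-dimethylphenyl)ethan-1-one | CC(=O)c1c(O)cc(C)c(Br)c1C
F6 | step 14 | 2-acetyl-4-bromo-3,5-dimethylphenyl tert-butyl carbonate | CC(=O)c1c(OC(=O)OC(C)(C)C)cc(C)c(Br)c1C
F7 | step 14 | 4-bromo-3,5-dimethyl-2-(2-methylbut-3-en-2-yl)phenol | C=CC(C)(C)c1c(O)cc(C)c(Br)c1C
F8 | step 8 | analogue of 12 with an axial hydroxymethyl group at C9' in place of the methyl group | CC(C)(C)[Si](C)(C)OC[C@H]1[C@@H](CO)CC[C@H]2OC(C)(C)[C@H](O[Si](C)(C)C)CC[C@@]21C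
F9 | step 8 | analogue of 12 with an axial iodomethyl group at C9' in place of the methyl group | CC(C)(C)[Si](C)(C)OC[C@H]1[C@@H](CI)CC[C@H]2OC(C)(C)[C@H](O[Si](C)(C)C)CC[C@@]21C
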